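**Plan**

- Retrosynthesis: the three O-isopropyl bonds are cut last. Ring A is then unravelled across C4a–C5 to a 3-isopropoxy-4-methoxycyclobutenone that sits on the oxygen-flanked carbon of a γ-pyranone.
- The C8–C8a bond is cut next (6-lithiopyranone plus isopropyl semisquarate, methyl capture of the alkoxide). The pyranone is cut at O1–C8a and C4a–C8a (amide acetal carbon), C3–C4 (acetyl) and C2–C1' (aryllithium plus Weinreb amide).
- Forward order: ring B is dressed from isovanillin, ring C is built as a monocyclic 2-aryl-3-methoxy-4-pyranone, and ring A is made last from the four-membered ring. One BCl3 step then frees the three phenols.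
- Enabling feature: ring A carries C5–OH para to C8–OMe, with C7–O beside C8 and C6–H beside C5. A 3-alkoxy-4-methoxycyclobutenone made from a semisquarate delivers exactly this array when it expands onto an alkene, here the pyranone CH=C bond that becomes C4a–C8a.
- Stereochemistry: the target has no stereocentre; the racemic centres of 11, 15, 19 and 21 are erased downstream.

Key step: step 10

Remark: flavone numbering (O1, C2 to C8a, primed ring B) is used for 20 to 23. In pyranone 13 the aryl group is on C2, the methoxy group on C3, and the free positions are C5–H (next to C=O) and C6–H (next to O).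

**Route**

Step 1
Reactants: 1 isovanillin (3-hydroxy-4-methoxybenzaldehyde)
Product: 2 3-isopropoxy-4-methoxybenzaldehyde
Conditions: 2-bromopropane, K2CO3, DMF, 60 °C
Reagents that add atoms: 2-bromopropane, CC(C)Br
Why: Williamson ether synthesis, in which the phenoxide displaces bromide from the secondary halide in a dipolar aprotic solvent and excess halide compensates for elimination.

Step 2
Reactants: 2 3-isopropoxy-4-methoxybenzaldehyde
Product: 4 3-isopropoxy-4-methoxyphenol, via aryl formate 3 (not isolated)
Conditions: mCPBA, CH2Cl2, 0 °C to rt; aq. NaHCO3 wash; then K2CO3 (cat.), MeOH, rt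
Reagents that add atoms: 3-chloroperoxybenzoic acid (mCPBA), OOC(=O)c1cccc(Cl)c1
Why: Baeyer–Villiger (Dakin-type) oxidation, in which the electron-rich aryl group migrates to oxygen to give the aryl formate, which mild methanolysis cleaves to the phenol.

Step 3
Reactants: 4 3-isopropoxy-4-methoxyphenol
Product: 5 2,4-diisopropoxy-1-methoxybenzene
Conditions: 2-bromopropane, K2CO3, DMF, 60 °C
Reagents that add atoms: 2-bromopropane, CC(C)Br
Why: Williamson ether synthesis on an unhindered phenoxide, as in step 1.

Step 4
Reactants: 5 2,4-diisopropoxy-1-methoxybenzene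
Product: 6 1-bromo-2,4-diisopropoxy-5-methoxybenzene
Conditions: NBS, MeCN, 0 °C
Reagents that add atoms: N-bromosuccinimide, O=C1CCC(=O)N1Br
Why: Electrophilic aromatic bromination, which should go to C5 because it is ortho to one isopropoxy group and para to the other and is far less hindered than C3 between the two ethers.

Step 5
Reactants: 6 1-bromo-2,4-diisopropoxy-5-methoxybenzene; 7 N,2-dimethoxy-N-methylacetamide
Product: 10 1-(2,4-diisopropoxy-5-methoxyphenyl)-2-methoxyethan-1-one, via aryllithium 8 (not isolated), via tetrahedral lithium adduct 9 (not isolated)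
Conditions: n-BuLi, THF, −78 °C; then 7, −78 to 0 °C; 1 M HCl
Reagents that add atoms: none
Why: Bromine–lithium exchange followed by Weinreb ketone synthesis, in which the chelated tetrahedral adduct survives until work-up and so prevents a second addition.

Step 6
Reactants: 10 1-(2,4-diisopropoxy-5-methoxyphenyl)-2-methoxyethan-1-one
Product: 11 racemic 1-(2,4-diisopropoxy-5-methoxyphenyl)-2-methoxybutane-1,3-dione
Conditions: AcCl, MgBr2·OEt2, i-Pr2NEt, CH2Cl2, rt
Reagents that add atoms: acetyl chloride, CC(=O)Cl
Why: Soft-enolisation C-acylation (a Claisen-type condensation through a magnesium enolate), favoured because the α-methoxy ketone chelates magnesium and the magnesium diketonate of the product resists a second acylation.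

Step 7
Reactants: 11 racemic 1-(2,4-diisopropoxy-5-methoxyphenyl)-2-methoxybutane-1,3-dione
Product: 13 2-(2,4-diisopropoxy-5-methoxyphenyl)-3-methoxy-4H-pyran-4-one, via enaminone 12 (not isolated)
Conditions: Me2NCH(OMe)2, toluene, 90 °C; then AcOH, 80 °C
Reagents that add atoms: N,N-dimethylformamide dimethyl acetal, COC(OC)N(C)C
Why: Enaminone condensation at the only methyl ketone followed by acid-promoted 6-endo addition of the aryl ketone enol oxygen to the enaminone carbon and loss of dimethylamine, the standard γ-pyrone synthesis from 1,3-diketones.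

Step 8
Reactants: 14 diisopropyl squarate
Product: 16 3-isopropoxycyclobut-3-ene-1,2-dione, via hydroxycyclobutenone 15 (not isolated)
Conditions: LiAlH(OtBu)3, THF, −78 to 0 °C; 1 M HCl work-up; then conc. aq. HCl (cat.), CH2Cl2, rt
Reagents that add atoms: water, O
Why: Selective hydride 1,2-reduction of one squarate carbonyl followed by acid-catalysed allylic transposition, in which the carbinol oxygen leaves as water, water adds to the dialkoxy-stabilised cation and isopropanol is expelled (the established squarate-to-semisquarate conversion).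

Step 9
Reactants: 13 2-(2,4-diisopropoxy-5-methoxyphenyl)-3-methoxy-4H-pyran-4-one; 16 3-isopropoxycyclobut-3-ene-1,2-dione
Product: 19 racemic 3-isopropoxy-4-methoxy-4-[6-(2,4-diisopropoxy-5-methoxyphenyl)-5-methoxy-4-oxo-4H-pyran-2-yl]cyclobut-2-en-1-one, via 6-lithiopyranone 17 (not isolated), via lithium alkoxide 18 (not isolated)
Conditions: 13 added to lithium 2,2,6,6-tetramethylpiperidide, THF, −78 °C; cannulated onto 16, THF, −78 °C; then MeOTf, −78 to 0 °C
Reagents that add atoms: methyl trifluoromethanesulfonate, COS(=O)(=O)C(F)(F)F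
Why: Directed deprotonation of the oxygen-flanked vinylic C6–H (as in the α-lithiation of chromones, 4-pyridones and β-alkoxyacrylates), 1,2-addition of the vinyllithium to the ketone-like carbonyl next to C–O-isopropyl (the other carbonyl is a deactivated vinylogous ester), and O-methylation of the tertiary lithium alkoxide by the hard methylating agent.

Step 10
Reactants: 19 racemic 3-isopropoxy-4-methoxy-4-[6-(2,4-diisopropoxy-5-methoxyphenyl)-5-methoxy-4-oxo-4H-pyran-2-yl]cyclobut-2-en-1-one
Product: 22 2-(2,4-diisopropoxy-5-methoxyphenyl)-5-hydroxy-7-isopropoxy-3,8-dimethoxy-4H-chromen-4-one, via dienylketene 20 (not isolated), via cyclohexadienone 21 (not isolated)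
Conditions: toluene (degassed, dilute), 110 °C
Reagents that add atoms: none
Why: Heating opens the cyclobutenone by conrotatory four-electron electrocyclic cleavage of the C1–C4 bond, and the 4-methoxy group, the strongest π-donor on that carbon, rotates outward so that the pyranonyl group turns inward and the (Z)-dienylketene 20 results. Ring A then closes by a thermally allowed disrotatory six-electron electrocyclisation in which the electrophilic ketene carbon (future C5) bonds to the free pyranone CH (future C4a, the nucleophilic α-carbon of a vinylogous ester), giving dienone 21, whose doubly activated C4a hydrogen is lost on tautomerisation to the hydrogen-bonded 5-hydroxyflavone. The closest known reaction type is the Moore rearrangement of 4-alkoxy-4-alkenyl- and 4-(hetero)arylcyclobutenones to para-alkoxyphenols. No stereocentre is created, since the racemic centre of 19 becomes the sp2 carbon C8 and the transient centre at C4a of 21 is removed by enolisation. The only selectivity demanded is the outward torquoselectivity of the methoxy group; the closure site is unambiguous because the pyranone carbon that bears the four-membered ring has the CH on one side and the ring oxygen on the other, and the order 5-OH, 6-H, 7-O-isopropyl, 8-OMe was already fixed by the regiochemistry of step 9.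

Step 11
Reactants: 22 2-(2,4-diisopropoxy-5-methoxyphenyl)-5-hydroxy-7-isopropoxy-3,8-dimethoxy-4H-chromen-4-one
Product: 23 5,7,2',4'-tetrahydroxy-3,8,5'-trimethoxyflavone
Conditions: BCl3 (excess), CH2Cl2, −78 to 0 °C; then H2O
Reagents that add atoms: none
Why: Lewis-acid ether cleavage, in which BCl3 removes the three secondary isopropyl groups as 2-chloropropane much faster than it attacks methyl ethers, while the six-membered 5-O–B–O=C4 chelate keeps the carbonyl from assisting loss of the 3-methyl group.

**Compound list**

1 | isovanillin (3-hydroxy-4-methoxybenzaldehyde) | COc1ccc(C=O)cc1O | starting material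
2 | 3-isopropoxy-4-methoxybenzaldehyde | COc1ccc(C=O)cc1OC(C)C | intermediate
3 | 3-isopropoxy-4-methoxyphenyl formate (not isolated) | COc1ccc(OC=O)cc1OC(C)C | intermediate
4 | 3-isopropoxy-4-methoxyphenol | COc1ccc(O)cc1OC(C)C | intermediate
5 | 2,4-diisopropoxy-1-methoxybenzene | COc1ccc(OC(C)C)cc1OC(C)C | intermediate
6 | 1-bromo-2,4-diisopropoxy-5-methoxybenzene | COc1cc(Br)c(OC(C)C)cc1OC(C)C | intermediate
7 | N,2-dimethoxy-N-methylacetamide | COCC(=O)N(C)OC | starting material
8 | (2,4-diisopropoxy-5-methoxyphenyl)lithium (not isolated) | [Li]c1cc(OC)c(OC(C)C)cc1OC(C)C | intermediate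
9 | lithium 1-(2,4-diisopropoxy-5-methoxyphenyl)-2-methoxy-1-[methoxy(methyl)amino]ethan-1-olate (not isolated) | COCC(O[Li])(N(C)OC)c1cc(OC)c(OC(C)C)cc1OC(C)C | intermediate
10 | 1-(2,4-diisopropoxy-5-methoxyphenyl)-2-methoxyethan-1-one | COCC(=O)c1cc(OC)c(OC(C)C)cc1OC(C)C | intermediate
11 | racemic 1-(2,4-diisopropoxy-5-methoxyphenyl)-2-methoxybutane-1,3-dione | CC(=O)C(OC)C(=O)c1cc(OC)c(OC(C)C)cc1OC(C)C | intermediate
12 | racemic (E)-1-(2,4-diisopropoxy-5-methoxyphenyl)-5-(dimethylamino)-2-methoxypent-4-ene-1,3-dione (not isolated) | CN(C)/C=C/C(=O)C(OC)C(=O)c1cc(OC)c(OC(C)C)cc1OC(C)C | intermediate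
13 | 2-(2,4-diisopropoxy-5-methoxyphenyl)-3-methoxy-4H-pyran-4-one | COc1cc(-c2occc(=O)c2OC)c(OC(C)C)cc1OC(C)C | intermediate
14 | diisopropyl squarate (3,4-diisopropoxycyclobut-3-ene-1,2-dione) | CC(C)OC1=C(OC(C)C)C(=O)C1=O | starting material
15 | racemic 4-hydroxy-2,3-diisopropoxycyclobut-2-en-1-one (not isolated) | CC(C)OC1=C(OC(C)C)C(O)C1=O | intermediate
16 | 3-isopropoxycyclobut-3-ene-1,2-dione | CC(C)OC1=CC(=O)C1=O | intermediate
17 | [6-(2,4-diisopropoxy-5-methoxyphenyl)-5-methoxy-4-oxo-4H-pyran-2-yl]lithium (not isolated) | [Li]c1cc(=O)c(OC)c(-c2cc(OC)c(OC(C)C)cc2OC(C)C)o1 | intermediate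
18 | racemic lithium 1-[6-(2,4-diisopropoxy-5-methoxyphenyl)-5-methoxy-4-oxo-4H-pyran-2-yl]-2-isopropoxy-4-oxocyclobut-2-en-1-olate (not isolated) | [Li]OC1(c2cc(=O)c(OC)c(-c3cc(OC)c(OC(C)C)cc3OC(C)C)o2)C(OC(C)C)=CC1=O | intermediate
19 | racemic 3-isopropoxy-4-methoxy-4-[6-(2,4-diisopropoxy-5-methoxyphenyl)-5-methoxy-4-oxo-4H-pyran-2-yl]cyclobut-2-en-1-one | COC1(c2cc(=O)c(OC)c(-c3cc(OC)c(OC(C)C)cc3OC(C)C)o2)C(OC(C)C)=CC1=O | intermediate
20 | (Z)-3-isopropoxy-4-methoxy-4-[6-(2,4-diisopropoxy-5-methoxyphenyl)-5-methoxy-4-oxo-4H-pyran-2-yl]buta-1,3-dien-1-one, the dienylketene (not isolated) | O=C=C/C(OC(C)C)=C(OC)\c1cc(=O)c(OC)c(-c2cc(OC)c(OC(C)C)cc2OC(C)C)o1 | intermediate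
21 | racemic 2-(2,4-diisopropoxy-5-methoxyphenyl)-7-isopropoxy-3,8-dimethoxy-4aH-chromene-4,5-dione (not isolated) | O=C1C=C(OC(C)C)C(OC)=C2OC(c3cc(OC)c(OC(C)C)cc3OC(C)C)=C(OC)C(=O)C12 | intermediate
22 | 2-(2,4-diisopropoxy-5-methoxyphenyl)-5-hydroxy-7-isopropoxy-3,8-dimethoxy-4H-chromen-4-one | COc1cc(-c2oc3c(OC)c(OC(C)C)cc(O)c3c(=O)c2OC)c(OC(C)C)cc1OC(C)C | intermediate
23 | 5,7,2',4'-tetrahydroxy-3,8,5'-trimethoxyflavone | COc1cc(-c2oc3c(OC)c(O)cc(O)c3c(=O)c2OC)c(O)cc1O | target

**Step count and risks**

Total step count: 11. Longest linear sequence: 10 (steps 1 to 7, then 9, 10 and 11; step 8 is the one-step side branch).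

Steps most likely to fail:

Step 9. Deprotonation may take place at the carbonyl-flanked C5–H instead of C6–H, the lithiated pyranone may add to pyranone that has not yet been deprotonated, and methyl triflate may alkylate the pyranone carbonyl oxygen in competition with the hindered alkoxide. The fallback sets out from pyranone 13 and rejoins the route at the 6-lithiopyranone 17. Zincation of 13 with Zn(TMP)2·2MgCl2·2LiCl (TMP = 2,2,6,6-tetramethylpiperidide) in THF should give bis[6-(2,4-diisopropoxy-5-methoxyphenyl)-5-methoxy-4-oxo-4H-pyran-2-yl]zinc F1 (not isolated); magnesium chloride bound to the carbonyl oxygen steers the amide to the oxygen-flanked CH, and the zinc species does not add to pyranones. Iodine should then convert it to 2-(2,4-diisopropoxy-5-methoxyphenyl)-6-iodo-3-methoxy-4H-pyran-4-one F2, which is isolated and its regiochemistry confirmed. Iodine–lithium exchange of F2 with n-BuLi in THF at −100 °C generates 17 instantly, in the absence of free pyranone and amine, and the addition to 16 and methyl capture follow as in step 9.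

Step 10. The ketene may be consumed by dimerisation or by traces of nucleophiles before it closes onto the cross-conjugated pyranone double bond, or ring opening of the fully substituted methyl ether may demand temperatures at which the product degrades. The fallback sets out from lithium alkoxide 18 and rejoins the route at 22. Quenching 18 with aqueous NH4Cl instead of methyl triflate should give racemic 4-hydroxy-3-isopropoxy-4-[6-(2,4-diisopropoxy-5-methoxyphenyl)-5-methoxy-4-oxo-4H-pyran-2-yl]cyclobut-2-en-1-one F3. Heating F3 in toluene under argon runs the same ring expansion in the less hindered hydroxy series (the classical hydroquinone variant, with hydroxyl as the outward-rotating donor) and should give 2-(2,4-diisopropoxy-5-methoxyphenyl)-5,8-dihydroxy-7-isopropoxy-3-methoxy-4H-chromen-4-one F4. Without exposure to air, one equivalent of MeI with K2CO3 in acetone should methylate the free 8-OH only, because the 5-OH is held by the hydrogen bond to the C4 carbonyl, giving 22.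

Step 7. Methyl transfer from the amide acetal to the enol oxygen of the diketone, and retro-Claisen loss of the acetyl group in the basic medium, may outrun condensation at the methyl group. The fallback sets out from ketone 10 and rejoins the route at pyranone 13, replacing steps 6 and 7. Soft-enolisation acylation of 10 (MgBr2·OEt2, i-Pr2NEt, CH2Cl2) with (E)-3-ethoxyacryloyl chloride brings in the last ring carbon already at the right oxidation level and should give racemic (E)-1-(2,4-diisopropoxy-5-methoxyphenyl)-5-ethoxy-2-methoxypent-4-ene-1,3-dione F5. Trifluoroacetic acid in CH2Cl2 then closes the ring by conjugate addition of the enol oxygen and loss of ethanol to give 13.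

Further compounds
F1 | step 9 | bis[6-(2,4-diisopropoxy-5-methoxyphenyl)-5-methoxy-4-oxo-4H-pyran-2-yl]zinc (not isolated) | COc1cc(-c2oc([Zn]c3cc(=O)c(OC)c(-c4cc(OC)c(OC(C)C)cc4OC(C)C)o3)cc(=O)c2OC)c(OC(C)C)cc1OC(C)C
F2 | step 9 | 2-(2,4-diisopropoxy-5-methoxyphenyl)-6-iodo-3-methoxy-4H-pyran-4-one | COc1cc(-c2oc(I)cc(=O)c2OC)c(OC(C)C)cc1OC(C)C
F3 | step 10 | racemic 4-hydroxy-3-isopropoxy-4-[6-(2,4-diisopropoxy-5-methoxyphenyl)-5-methoxy-4-oxo-4H-pyran-2-yl]cyclobut-2-en-1-one | COc1cc(-c2oc(C3(O)C(OC(C)C)=CC3=O)cc(=O)c2OC)c(OC(C)C)cc1OC(C)C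
F4 | step 10 | 2-(2,4-diisopropoxy-5-methoxyphenyl)-5,8-dihydroxy-7-isopropoxy-3-methoxy-4H-chromen-4-one | COc1cc(-c2oc3c(O)c(OC(C)C)cc(O)c3c(=O)c2OC)c(OC(C)C)cc1OC(C)C
F5 | step 7 | racemic (E)-1-(2,4-diisopropoxy-5-methoxyphenyl)-5-ethoxy-2-methoxypent-4-ene-1,3-dione | CCO/C=C/C(=O)C(OC)C(=O)c1cc(OC)c(OC(C)C)cc1OC(C)C
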